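Work in litres per mole per minute, the unit of a second-order constant k, and describe this flask with a single k.

- noon: starting material 0.74 M; second substrate 0.50 equiv; coupling partner 1.5 equiv; free catalyst 0.81 mol%; the very flask that is asked about, followed so far
- flask: starting material 0.74 M; second substrate 0.500 equiv; coupling partner 1.50 equiv; free catalyst 0.81 mol%; time 25 min

- noon (time / min: target / %, starting material / %): 0.333: 3.3, 96.3; 0.833: 7.7, 91.1; 1.50: 14.7, 85.0; 2.50: 22.0, 77.5; 3.00: 25.0, 73.3; 5.00: 35.7, 61.4

(readings scatter by 0.3 percentage points)

1. concentration of target at 25 min, in M
2. concentration of starting material at 25 min, in M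
3. concentration of over-reaction product at 25 min, in M

- what was read earlier has a scatter of 0.3 percentage points, one standard deviation

Assume a rate k[A][B], with A the starting material and B the coupling partner, one B lost per A, and the catalyst concentration held. Let a be the fraction of A left and r the equivalents of B. Integration gives a = (r − 1)/(rE − 1), with E = exp[(1 − 1/r)t/τ]. Here τ = 1/(k[B]) at the charge.

The noon reading of 61.4% at 5.00 min gives k = 0.103 /M/min, and the reading at 2.50 min gives 0.0999 /M/min. Take from this 8.76 min as τ, the pseudo-first-order time of A at the charged coupling partner and catalyst. At 25 min my reckoning leaves a = 17.3%, or 0.128 M of A.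

The forecast says 0.44 M target, 0.15 M starting material and 0.15 M over-reaction product, reading the balance gap as “target going on to over-reaction product”.

The flask gives 0.451 M target, 0.164 M starting material and 0.124 M over-reaction product, so its 22.1% of A is more than my 17.3%.

    catalyst intermediate A → spent catalyst (k = 7.75 × 10⁻⁵ /s)
    coupling partner + catalyst intermediate A → free catalyst + target (k = 0.553 /M/s)
    coupling partner + target → over-reaction product (k = 6.10 × 10⁻⁴ /M/s)
    starting material + free catalyst ⇌ catalyst intermediate A (K = 1.20 /M, k = 1.65 /M/s)
    coupling partner + catalyst intermediate B → free catalyst + second product (k = 0.437 /M/s)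
    coupling partner → decomposed reagent (k = 1.42 × 10⁻⁴ /s)
    second substrate + free catalyst ⇌ catalyst intermediate B (K = 2.10 /M, k = 0.120 /M/s)

In the flask asked about, at 5.03 min, catalyst intermediate A falls back 3.4 times faster than it goes on. In the same flask at 25.0 min, free catalyst, at 70.2% of the catalyst charged, is the resting state. Now scale τ for the flask charged with 0.30 M of starting material, equivalents and loading held: coupling partner and catalyst both shrink with the charge, so in the assumed rate τ grows by the square of 2.47, to 53.3 min. There 25 min is 0.469 τ, against 2.85 τ in the flask asked about, and a comes to 66.3%; that dilute flask holds 60.2% of its charged starting material, free form alone, at 25.0 min.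

All runs were computed with constants of no real substance, and the scatter is random.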